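**Strategy.** Everything rests on building ring A instead of selectively arylating a hydroquinone. Ring A's hydroxyl carbon, the para carbon that carries the ether oxygen to ring D, and the carbon ortho to that ether that carries the two-carbon bridge to ring B are mapped onto a 2-aryloxyfuran and a terminal ynone. One Diels–Alder/bridge-opening operation forms two C–C bonds of ring A and turns the furan oxygen into the free phenol, with the acyl bridge ortho to the aryl ether. The precursors are a furan already bearing rings D and C (with the bromide for the closing Ullmann etherification to ring B) and a silyl-protected ring B benzyl ethynyl ketone.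

Key step: step 9

Remark on the chemistry: salt 1 is assumed to be bought; alkene 3 is carried as an E/Z mixture because both isomers converge in step 2; cycloadduct 13 is racemic and loses its stereocentres on aromatisation; the target is achiral, so no stereocontrol is needed.

**Step 1**
Reactants: 1 (4-bromobenzyl)triphenylphosphonium bromide; 2 3-hydroxybenzaldehyde
Product: 3 3-[2-(4-bromophenyl)ethenyl]phenol (E/Z mixture)
Conditions: KOtBu (2.4 equiv), THF, 0 °C to rt; aq. NH4Cl
Reagents that add atoms: none
Why: Wittig olefination with a semi-stabilised benzylic ylide, the extra base holding the phenol as a phenoxide that is meta to the aldehyde and so does not deactivate it.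

**Step 2**
Reactants: 3 3-[2-(4-bromophenyl)ethenyl]phenol
Product: 4 3-[2-(4-bromophenyl)ethyl]phenol
Conditions: TsNHNH2, NaOAc, THF/H2O, reflux
Reagents that add atoms: none
Why: Diimide generated in situ transfers two hydrogens to the C=C bond in a concerted step and, unlike catalytic hydrogenation, cannot touch the aryl bromide.

**Step 3**
Reactants: 4 3-[2-(4-bromophenyl)ethyl]phenol; 5 methyl 5-nitrofuran-2-carboxylate
Product: 6 methyl 5-{3-[2-(4-bromophenyl)ethyl]phenoxy}furan-2-carboxylate
Conditions: K2CO3, DMSO, 60 °C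
Reagents that add atoms: none
Why: Nucleophilic aromatic substitution (addition–elimination) in which the phenoxide attacks C5 of the ester-activated furan and expels nitrite, a displacement known for 5-nitro-2-furoates, while the unactivated aryl bromide is inert.

**Step 4**
Reactants: 6 methyl 5-{3-[2-(4-bromophenyl)ethyl]phenoxy}furan-2-carboxylate
Product: 7 5-{3-[2-(4-bromophenyl)ethyl]phenoxy}furan-2-carboxylic acid
Conditions: LiOH·H2O, THF/MeOH/H2O, rt; then cold 1 M HCl to pH 3
Reagents that add atoms: lithium hydroxide, [Li+].[OH-]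
Why: Ordinary ester saponification, run at room temperature so that the carboxylate forms before hydroxide can attack the aryloxy-bearing furan carbon.

**Step 5**
Reactants: 7 5-{3-[2-(4-bromophenyl)ethyl]phenoxy}furan-2-carboxylic acid
Product: 8 2-{3-[2-(4-bromophenyl)ethyl]phenoxy}furan
Conditions: Ag2CO3 (10 mol %), AcOH (5 mol %), DMSO, 120 °C
Reagents that add atoms: none
Why: Silver-catalysed protodecarboxylation of a heteroaromatic 2-carboxylic acid (silver carboxylate, loss of CO2 to a furyl–silver species, protonolysis), eased by the donor at C5 and milder than the copper/quinoline variant, so the aryl bromide is spared.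

**Step 6**
Reactants: 9 3-hydroxy-4-methoxyphenylacetic acid
Product: 10 2-(3-hydroxy-4-methoxyphenyl)-N-methoxy-N-methylacetamide
Conditions: MeNHOMe·HCl, EDC·HCl, HOBt, Et3N, CH2Cl2, 0 °C to rt
Reagents that add atoms: N,O-dimethylhydroxylamine hydrochloride, CNOC.Cl
Why: Carbodiimide amide coupling to the Weinreb amide, which tolerates the free phenol because the amine outcompetes it for the active ester and any aryl ester formed is aminolysed.

**Step 7**
Reactants: 10 2-(3-hydroxy-4-methoxyphenyl)-N-methoxy-N-methylacetamide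
Product: 11 N-methoxy-2-{4-methoxy-3-[(triisopropylsilyl)oxy]phenyl}-N-methylacetamide
Conditions: TIPSCl, imidazole, DMF, rt to 40 °C
Reagents that add atoms: chlorotriisopropylsilane, CC(C)[Si](Cl)(C(C)C)C(C)C
Why: Standard imidazole-promoted silylation of a phenol, the bulky triisopropylsilyl ether being chosen because it withstands the Grignard addition, the cycloaddition and carbonate/MeI yet falls to hot KOH in step 11.

**Step 8**
Reactants: 11 N-methoxy-2-{4-methoxy-3-[(triisopropylsilyl)oxy]phenyl}-N-methylacetamide
Product: 12 1-{4-methoxy-3-[(triisopropylsilyl)oxy]phenyl}but-3-yn-2-one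
Conditions: HC≡CMgBr (3 equiv), THF, 0 °C; inverse quench into cold aq. NaHSO4
Reagents that add atoms: ethynylmagnesium bromide, C#C[Mg]Br
Why: Weinreb ketone synthesis in which the chelated tetrahedral intermediate prevents over-addition, and the cold acidic inverse quench protonates the liberated hydroxylamine before it can add to the ynone.

**Step 9**
Reactants: 8 2-{3-[2-(4-bromophenyl)ethyl]phenoxy}furan; 12 1-{4-methoxy-3-[(triisopropylsilyl)oxy]phenyl}but-3-yn-2-one
Product: 14 1-(2-{3-[2-(4-bromophenyl)ethyl]phenoxy}-5-hydroxyphenyl)-2-{4-methoxy-3-[(triisopropylsilyl)oxy]phenyl}ethan-1-one, via oxanorbornadiene cycloadduct 13 (not isolated)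
Conditions: PhMe (1 M), 12 (1.3 equiv), 80 °C; then PPTS (cat.), CH2Cl2, rt
Reagents that add atoms: none
Why: The donor-substituted furan adds across the electron-poor alkyne in an asynchronous, possibly stepwise, [4+2] cycloaddition in which the most nucleophilic furan carbon, the unsubstituted C5, bonds to the alkyne terminus and the aryloxy-bearing C2 bonds to the acyl-bearing carbon, giving oxanorbornadiene 13. The bridge C–O bond at the aryloxy-bearing bridgehead of 13 then ionises, because the cation formed is an aryloxy-stabilised oxocarbenium ion, and loss of the proton at the other bridgehead aromatises the ring, so the furan oxygen becomes the ring A hydroxyl para to the aryl ether and the acyl group ends ortho to that ether. The closest known reaction type is the Diels–Alder/ring-opening benzannulation of 2-alkoxyfurans with acetylenic ketones and esters to hydroquinone monoethers; the aryloxy group is a weaker donor, hence the heating and the mild acid finish. Ring A is closed by an intermolecular [4+2] cycloaddition that forms two C–C bonds, followed by opening of the oxygen bridge, and the two bridgehead stereocentres of racemic 13 disappear in 14. The selectivities required are the head-to-tail orientation and bridge opening toward the aryloxy carbon, both fixed by the polarisation of the 2-oxygenated furan against the ynone, while concentrated, aprotic, base-free conditions should suppress open-chain Michael adducts and addition of the product phenol to the ynone.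

**Step 10**
Reactants: 14 1-(2-{3-[2-(4-bromophenyl)ethyl]phenoxy}-5-hydroxyphenyl)-2-{4-methoxy-3-[(triisopropylsilyl)oxy]phenyl}ethan-1-one
Product: 15 1-(2-{3-[2-(4-bromophenyl)ethyl]phenoxy}-5-methoxyphenyl)-2-{4-methoxy-3-[(triisopropylsilyl)oxy]phenyl}ethan-1-one
Conditions: MeI, K2CO3, acetone, rt to 40 °C
Reagents that add atoms: iodomethane, CI
Why: Williamson O-methylation of the only free phenol under mild carbonate conditions, which are too weakly basic to C-alkylate the benzylic ketone or to cleave the aryl silyl ether.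

**Step 11**
Reactants: 15 1-(2-{3-[2-(4-bromophenyl)ethyl]phenoxy}-5-methoxyphenyl)-2-{4-methoxy-3-[(triisopropylsilyl)oxy]phenyl}ethan-1-one
Product: 17 5-[2-(2-{3-[2-(4-bromophenyl)ethyl]phenoxy}-5-methoxyphenyl)ethyl]-2-methoxyphenol, via hydrazone 16 (not isolated)
Conditions: N2H4·H2O, diethylene glycol, 130 °C; then KOH, 195 °C (water distilled off); dil. HCl
Reagents that add atoms: none
Why: Wolff–Kishner reduction (Huang-Minlon procedure) takes the ketone to CH2 through the hydrazone anion and loss of N2, avoiding the benzylic cation of an acidic silane reduction that the ortho aryloxy ring could trap as a xanthene, while the same hot hydroxide cleaves the aryl silyl ether to free the ring B phenol and leaves the unactivated aryl bromide and the diaryl ether alone.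

**Step 12**
Reactants: 17 5-[2-(2-{3-[2-(4-bromophenyl)ethyl]phenoxy}-5-methoxyphenyl)ethyl]-2-methoxyphenol
Product: 18 dihydroptychantol A di-O-methyl ether (18-membered macrocycle with OMe on ring A and on ring B)
Conditions: CuI, N,N-dimethylglycine·HCl, Cs2CO3, 1,4-dioxane, 100 °C, slow addition to 2 mM
Reagents that add atoms: none
Why: Intramolecular Ullmann diaryl ether synthesis under ligand-accelerated copper catalysis and high dilution, with a single phenol and a single aryl bromide in the substrate so that only the ring B to ring C ether of the 18-membered ring can form.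

**Step 13**
Reactants: 18 dihydroptychantol A di-O-methyl ether
Product: 19 dihydroptychantol A
Conditions: BBr3, CH2Cl2, −78 °C to rt; then H2O
Reagents that add atoms: none
Why: Boron tribromide cleavage of both aryl methyl ethers through aryl borates, a standard final step that leaves diaryl ethers untouched.

**Compound list**
1 | (4-bromobenzyl)triphenylphosphonium bromide | [Br-].Brc1ccc(C[P+](c2ccccc2)(c2ccccc2)c2ccccc2)cc1 | starting material
2 | 3-hydroxybenzaldehyde | O=Cc1cccc(O)c1 | starting material
3 | 3-[2-(4-bromophenyl)ethenyl]phenol (E/Z mixture, geometry not specified) | Oc1cccc(C=Cc2ccc(Br)cc2)c1 | intermediate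
4 | 3-[2-(4-bromophenyl)ethyl]phenol | Oc1cccc(CCc2ccc(Br)cc2)c1 | intermediate
5 | methyl 5-nitrofuran-2-carboxylate | COC(=O)c1ccc(o1)[N+](=O)[O-] | starting material
6 | methyl 5-{3-[2-(4-bromophenyl)ethyl]phenoxy}furan-2-carboxylate | COC(=O)c1ccc(o1)Oc1cccc(CCc2ccc(Br)cc2)c1 | intermediate
7 | 5-{3-[2-(4-bromophenyl)ethyl]phenoxy}furan-2-carboxylic acid | OC(=O)c1ccc(o1)Oc1cccc(CCc2ccc(Br)cc2)c1 | intermediate
8 | 2-{3-[2-(4-bromophenyl)ethyl]phenoxy}furan | o1cccc1Oc1cccc(CCc2ccc(Br)cc2)c1 | intermediate
9 | 3-hydroxy-4-methoxyphenylacetic acid | COc1ccc(CC(=O)O)cc1O | starting material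
10 | 2-(3-hydroxy-4-methoxyphenyl)-N-methoxy-N-methylacetamide | COc1ccc(CC(=O)N(C)OC)cc1O | intermediate
11 | N-methoxy-2-{4-methoxy-3-[(triisopropylsilyl)oxy]phenyl}-N-methylacetamide | COc1ccc(CC(=O)N(C)OC)cc1O[Si](C(C)C)(C(C)C)C(C)C | intermediate
12 | 1-{4-methoxy-3-[(triisopropylsilyl)oxy]phenyl}but-3-yn-2-one | C#CC(=O)Cc1ccc(OC)c(O[Si](C(C)C)(C(C)C)C(C)C)c1 | intermediate
13 | 1-{3-[2-(4-bromophenyl)ethyl]phenoxy}-2-({4-methoxy-3-[(triisopropylsilyl)oxy]phenyl}acetyl)-7-oxabicyclo[2.2.1]hepta-2,5-diene (racemic; bridgeheads tied by the oxygen bridge) | O=C(Cc1ccc(OC)c(O[Si](C(C)C)(C(C)C)C(C)C)c1)C1=CC2C=CC1(O2)Oc1cccc(CCc2ccc(Br)cc2)c1 | intermediate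
14 | 1-(2-{3-[2-(4-bromophenyl)ethyl]phenoxy}-5-hydroxyphenyl)-2-{4-methoxy-3-[(triisopropylsilyl)oxy]phenyl}ethan-1-one | Oc1ccc(Oc2cccc(CCc3ccc(Br)cc3)c2)c(c1)C(=O)Cc1ccc(OC)c(O[Si](C(C)C)(C(C)C)C(C)C)c1 | intermediate
15 | 1-(2-{3-[2-(4-bromophenyl)ethyl]phenoxy}-5-methoxyphenyl)-2-{4-methoxy-3-[(triisopropylsilyl)oxy]phenyl}ethan-1-one | COc1ccc(Oc2cccc(CCc3ccc(Br)cc3)c2)c(c1)C(=O)Cc1ccc(OC)c(O[Si](C(C)C)(C(C)C)C(C)C)c1 | intermediate
16 | hydrazone of ketone 15 (C=N geometry not specified) | COc1ccc(Oc2cccc(CCc3ccc(Br)cc3)c2)c(c1)C(=NN)Cc1ccc(OC)c(O[Si](C(C)C)(C(C)C)C(C)C)c1 | intermediate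
17 | 5-[2-(2-{3-[2-(4-bromophenyl)ethyl]phenoxy}-5-methoxyphenyl)ethyl]-2-methoxyphenol | COc1ccc(Oc2cccc(CCc3ccc(Br)cc3)c2)c(c1)CCc1ccc(OC)c(O)c1 | intermediate
18 | dihydroptychantol A di-O-methyl ether | COc1ccc2c(c1)CCc1ccc(OC)c(c1)Oc1ccc(cc1)CCc1cccc(c1)O2 | intermediate
19 | dihydroptychantol A | Oc1ccc2c(c1)CCc1ccc(O)c(c1)Oc1ccc(cc1)CCc1cccc(c1)O2 | target

**Totals.** Total step count: 13. Longest linear sequence: 10 steps (steps 1–5 and 9–13); the ynone branch (steps 6–8) joins at step 9.

**Steps most likely to fail**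

Step 9. The aryloxy group donates less than an alkoxy group, so cycloaddition may be slow enough for ynone self-condensation, or for stepwise Michael addition with cleavage of the furan ring, to take over. The fallback gives up the ring construction and makes the ring A to ring D ether by known substitution chemistry, setting out from 4 and rejoining at 17. Phenol 4 is heated with 2-fluoro-5-methoxybenzaldehyde and K2CO3 in DMA at 140 °C (nucleophilic aromatic substitution ortho to the formyl group) to give 2-{3-[2-(4-bromophenyl)ethyl]phenoxy}-5-methoxybenzaldehyde F1. Commercial 3-hydroxy-4-methoxybenzyl alcohol and PPh3·HBr in refluxing MeCN give (3-hydroxy-4-methoxybenzyl)triphenylphosphonium bromide F2. Wittig reaction of F1 with F2 and KOtBu (extra equivalent for the phenol) gives 5-[2-(2-{3-[2-(4-bromophenyl)ethyl]phenoxy}-5-methoxyphenyl)ethenyl]-2-methoxyphenol F3 as an E/Z mixture, and diimide reduction (TsNHNH2, NaOAc) gives 17.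

Step 12. Intermolecular etherification to oligomers, or protodebromination at copper, may outrun closure of the 18-membered ring. The fallback sets out from 17, changes the coupling from a halide displacement at 100 °C to an oxidative boron-based etherification at room temperature, and returns at 18. Miyaura borylation of 17 (B2pin2, PdCl2(dppf), KOAc, dioxane, 80 °C) gives 5-{2-[5-methoxy-2-(3-{2-[4-(4,4,5,5-tetramethyl-1,3,2-dioxaborolan-2-yl)phenyl]ethyl}phenoxy)phenyl]ethyl}-2-methoxyphenol F4. Oxidative cleavage of the pinacol ester (NaIO4, NH4OAc, acetone/H2O) gives [4-(2-{3-[2-(2-(3-hydroxy-4-methoxyphenyl)ethyl)-4-methoxyphenoxy]phenyl}ethyl)phenyl]boronic acid F5. Chan–Lam–Evans macrocyclisation of F5 (Cu(OAc)2, pyridine, Et3N, 4 Å molecular sieves, CH2Cl2, air, rt, high dilution) gives 18.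

Step 11. Hydrazone formation at the ortho-substituted ketone may stall, or the hot KOH may form azine or cleave an aryl methyl ether. The fallback sets out from 15, replaces the strongly basic high-temperature reduction by a mild hydride reduction of a sulfonylhydrazone, and returns at 17. Ketone 15 with TsNHNH2 (EtOH, cat. AcOH, reflux) gives the tosylhydrazone of 15 F6. Catecholborane (CHCl3, 0 °C) followed by NaOAc·3H2O at reflux gives {5-[2-(2-{3-[2-(4-bromophenyl)ethyl]phenoxy}-5-methoxyphenyl)ethyl]-2-methoxyphenoxy}triisopropylsilane F7. Bu4NF in THF removes the silyl group and gives 17.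

**Further compounds**
F1 | step 9 | 2-{3-[2-(4-bromophenyl)ethyl]phenoxy}-5-methoxybenzaldehyde | COc1ccc(Oc2cccc(CCc3ccc(Br)cc3)c2)c(C=O)c1
F2 | step 9 | (3-hydroxy-4-methoxybenzyl)triphenylphosphonium bromide | [Br-].COc1ccc(C[P+](c2ccccc2)(c2ccccc2)c2ccccc2)cc1O
F3 | step 9 | 5-[2-(2-{3-[2-(4-bromophenyl)ethyl]phenoxy}-5-methoxyphenyl)ethenyl]-2-methoxyphenol (E/Z mixture) | COc1ccc(Oc2cccc(CCc3ccc(Br)cc3)c2)c(C=Cc2ccc(OC)c(O)c2)c1
F4 | step 12 | 5-{2-[5-methoxy-2-(3-{2-[4-(4,4,5,5-tetramethyl-1,3,2-dioxaborolan-2-yl)phenyl]ethyl}phenoxy)phenyl]ethyl}-2-methoxyphenol | COc1ccc(Oc2cccc(CCc3ccc(cc3)B3OC(C)(C)C(C)(C)O3)c2)c(c1)CCc1ccc(OC)c(O)c1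
F5 | step 12 | [4-(2-{3-[2-(2-(3-hydroxy-4-methoxyphenyl)ethyl)-4-methoxyphenoxy]phenyl}ethyl)phenyl]boronic acid | COc1ccc(Oc2cccc(CCc3ccc(cc3)B(O)O)c2)c(c1)CCc1ccc(OC)c(O)c1
F6 | step 11 | tosylhydrazone of ketone 15 | COc1ccc(Oc2cccc(CCc3ccc(Br)cc3)c2)c(c1)C(=NNS(=O)(=O)c1ccc(C)cc1)Cc1ccc(OC)c(O[Si](C(C)C)(C(C)C)C(C)C)c1
F7 | step 11 | {5-[2-(2-{3-[2-(4-bromophenyl)ethyl]phenoxy}-5-methoxyphenyl)ethyl]-2-methoxyphenoxy}triisopropylsilane | COc1ccc(Oc2cccc(CCc3ccc(Br)cc3)c2)c(c1)CCc1ccc(OC)c(O[Si](C(C)C)(C(C)C)C(C)C)c1
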